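**Plan**

Cuts: (i) the acyl C–C3 bond of pyridone ring C, giving a decalin aldehyde and a 3-metallated 2,4-dialkoxypyridine N-oxide (masked N-hydroxypyridone); (ii) C5–C1', giving a 5-lithiopyridine and (R)-4-silyloxycyclohex-2-enone (ring D); (iii) C4a–C5 and C8–C8a of ring B, giving butadiene and a ring-A enone; (iv) ring A, giving Danishefsky's diene and an (E)-crotonoyl imide.
Enabling feature: ring B is saturated and cis-fused, so H-4a and H-8a lie on one face of ring A. A C4a=C8a enone alkene (C4 ketone) in a ring A that already holds C1 and C2 can therefore accept both ring-B bonds suprafacially, and the C4 ketone later becomes the C3=C4 alkene.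
Forward: ring A by catalytic asymmetric [4+2]; ring B by the butadiene [4+2]; then hydrogenation, enol triflate and formate reduction. In parallel, ring D is joined to the purchased pyridine (ring C), and oxirane ring E and the N-oxide are installed together. The halves are joined by Grignard addition, oxidation and one fluoride deprotection.
Stereochemistry: C1/C2 from a copper bis(oxazoline) catalyst and the (E)-alkene; C4a/C8a from suprafacial addition anti to the C1 side chain; C4' from a desymmetrising Kornblum–DeLaMare rearrangement; C1' from addition to the C4'-bearing enone; C5'/C6' from hydroxyl-directed epoxidation.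

Key step: step 5

Numbering: decalin C1–C8a as in the natural product (ring A = C1–C4, C4a, C8a; ring B = C4a–C8a). Ring D = C1'–C6' (C1' on pyridone C5, C4' the secondary carbinol, C5'/C6' the oxirane carbons).
Abbreviations: TBDPS = tert-butyldiphenylsilyl; TES = triethylsilyl; TMS = trimethylsilyl; TMSE = 2-(trimethylsilyl)ethyl; t-Bu-box = 2,2'-(propane-2,2-diyl)bis(4-tert-butyl-4,5-dihydro-1,3-oxazole); TASF = tris(dimethylamino)sulfonium difluorotrimethylsilicate.
Assumption: the quinidine-derived catalyst of step 12 is taken to remove the hydrogen at the (S)-configured bridgehead of 19. If the rotation of 20 shows the opposite sense, the quinine-derived pseudoenantiomer is used and nothing else changes.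

**Route**

Step 1
Reactants: 1 1,3-oxazolidin-2-one; 2 (E)-but-2-enoyl chloride
Product: 4 3-[(E)-but-2-enoyl]-1,3-oxazolidin-2-one, via lithium oxazolidinonide 3 (not isolated)
Conditions: n-BuLi, THF, −78 °C; then 2, −78 → 0 °C
Reagents that add atoms: none
Why: N-acylation of the lithiated carbamate by the acid chloride is fast at low temperature, which keeps the (E)-alkene in conjugation and provides the two-point-binding dienophile for step 2.

Step 2
Reactants: 4 3-[(E)-but-2-enoyl]-1,3-oxazolidin-2-one; 5 trans-1-methoxy-3-(trimethylsilyloxy)buta-1,3-diene (Danishefsky's diene)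
Product: 6 3-{[(1R,2S,6S)-2-methoxy-6-methyl-4-(trimethylsilyloxy)cyclohex-3-en-1-yl]carbonyl}-1,3-oxazolidin-2-one
Conditions: [Cu((R,R)-t-Bu-box)](SbF6)2 (10 mol %), CH2Cl2, −20 °C
Reagents that add atoms: none
Why: In this enantioselective Lewis-acid-catalysed Diels–Alder reaction the divalent copper centre chelates both imide carbonyls in a square-planar s-cis complex whose tert-butyl group covers the Cα-Re face, so the polarised diene bonds through its CH2 terminus to Cβ and through its CH(OMe) terminus to the Cα-Si face, which fixes the future C1 and C2 absolutely, makes them trans because the (E)-alkene adds suprafacially, and leaves an endo-derived methoxy centre that is erased in step 3.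

Step 3
Reactants: 6 cycloadduct
Product: 8 (4R,5S)-4-(hydroxymethyl)-5-methylcyclohex-2-en-1-one, via silyl enol ether alcohol 7 (not isolated)
Conditions: LiAlH4, THF, −78 → 0 °C; then 1 M HCl, THF, 0 °C → rt
Reagents that add atoms: none
Why: Hydride reduction of the exocyclic imide carbonyl leaves the silyl enol ether untouched, and the acidic work-up then hydrolyses it and eliminates methanol (β-elimination), so the enone appears only after the C1 substituent has lost its acidifying carbonyl group and the trans C1/C2 pair cannot epimerise.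

Step 4
Reactants: 8 (4R,5S)-4-(hydroxymethyl)-5-methylcyclohex-2-en-1-one
Product: 9 (4R,5S)-4-{[tert-butyl(diphenyl)silyl]oxymethyl}-5-methylcyclohex-2-en-1-one
Conditions: TBDPSCl, imidazole, CH2Cl2, 0 °C → rt
Reagents that add atoms: tert-butyl(chloro)diphenylsilane, CC(C)(C)[Si](Cl)(c1ccccc1)c1ccccc1
Why: Imidazole-promoted silylation of the primary alcohol installs a bulky, weakly Lewis-basic ether that survives aluminium Lewis acids and enlarges the C1 side chain for step 5.

Step 5
Reactants: 9 (4R,5S)-4-{[tert-butyl(diphenyl)silyl]oxymethyl}-5-methylcyclohex-2-en-1-one; 10 buta-1,3-diene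
Product: 11 (3S,4R,4aS,8aS)-4-{[tert-butyl(diphenyl)silyl]oxymethyl}-3-methyl-3,4,4a,5,8,8a-hexahydronaphthalen-1(2H)-one (cis-fused octalone)
Conditions: 10 (excess), EtAlCl2 (40 mol %), toluene, −20 → 20 °C, sealed vessel, short contact time; cold aq NaHCO3 quench
Reagents that add atoms: none
Why: EtAlCl2 binds the C4 carbonyl oxygen of 9, lowers the enone LUMO and lets s-cis butadiene add in a concerted, asynchronous, suprafacial [4+2] cycloaddition in which C8–C8a (at the β-carbon) forms ahead of C4a–C5. The closest known reaction type is the aluminium-halide-catalysed Diels–Alder addition of butadiene to 4-alkylcyclohex-2-enones, which gives cis-octalones by attack anti to the 4-substituent. Ring B closes by intermolecular [4+2] annulation, with four of its six carbons coming from 10 and both new σ-bonds ending on the ring-A alkene. C4a and C8a are tied to each other by suprafacial addition to a ring (Z)-alkene, so the fusion hydrogens must be cis; their relation to C1 is set by the CH2OTBDPS group, whose pseudoequatorial allylic C–C bond leans over its own face of the half-chair and meets the diene terminus bonding to C8a, whereas the opposite face offers only C1–H. The step needs facial selectivity and retention of the kinetic cis fusion: the bulky silyl ether raises the bias without tying up the Lewis acid, the equatorial C2 methyl group lies in the periphery of ring A and blocks neither face, and a short run with a cold basic quench keeps C4a from epimerising to the trans-octalone. Regiochemistry does not arise with the symmetrical diene, and 9 holds only one dienophilic alkene.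

Step 6
Reactants: 11 cis-octalone
Product: 12 (3S,4R,4aS,8aS)-4-{[tert-butyl(diphenyl)silyl]oxymethyl}-3-methyloctahydronaphthalen-1(2H)-one (cis-decalone)
Conditions: H2 (1 atm), Pd on carbon, EtOAc, rt
Reagents that add atoms: none
Why: Heterogeneous hydrogenation saturates the unhindered ring-B alkene under neutral conditions that neither reduce the ketone nor disturb the epimerisable C4a centre.

Step 7
Reactants: 12 cis-decalone
Product: 14 (3R,4R,4aS,8aS)-4-{[tert-butyl(diphenyl)silyl]oxymethyl}-3-methyl-3,4,4a,5,6,7,8,8a-octahydronaphthalen-1-yl trifluoromethanesulfonate, via potassium enolate 13 (not isolated)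
Conditions: KN(SiMe3)2, THF, −78 °C; then PhNTf2, −78 → 0 °C
Reagents that add atoms: N-phenylbis(trifluoromethanesulfonimide), O=S(=O)(N(c1ccccc1)S(=O)(=O)C(F)(F)F)C(F)(F)F
Why: Kinetic deprotonation by the bulky amide base takes a C3 methylene hydrogen in preference to the tertiary C4a–H, so O-triflation gives the C3=C4 enol triflate and the cis fusion is never enolised.

Step 8
Reactants: 14 enol triflate
Product: 15 tert-butyl{[(1R,2S,4aR,8aR)-2-methyl-1,2,4a,5,6,7,8,8a-octahydronaphthalen-1-yl]methoxy}diphenylsilane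
Conditions: Pd(OAc)2 (5 mol %), PPh3, HCO2H, n-Bu3N, DMF, 60 °C
Reagents that add atoms: none
Why: In this palladium-catalysed formate reduction of an enol triflate, oxidative addition to zerovalent palladium, formate exchange, decarboxylation and reductive elimination replace OTf by H at C4 without moving the alkene.

Step 9
Reactants: 15 silyl ether
Product: 16 [(1R,2S,4aR,8aR)-2-methyl-1,2,4a,5,6,7,8,8a-octahydronaphthalen-1-yl]methanol
Conditions: Bu4NF, THF, rt
Reagents that add atoms: none
Why: Fluoride-induced desilylation is driven by the strong Si–F bond and touches no other group of this hydrocarbon-like intermediate.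

Step 10
Reactants: 16 primary alcohol
Product: 17 (1R,2S,4aR,8aR)-2-methyl-1,2,4a,5,6,7,8,8a-octahydronaphthalene-1-carbaldehyde
Conditions: Dess–Martin periodinane, CH2Cl2, 0 °C → rt
Reagents that add atoms: none
Why: Dess–Martin oxidation stops at the aldehyde under near-neutral conditions, and C1 already holds its substituent trans to both neighbours, the thermodynamically preferred arrangement, so epimerisation is no threat.

Step 11
Reactants: 18 cyclohexa-1,3-diene
Product: 19 (1R,4S)-2,3-dioxabicyclo[2.2.2]oct-5-ene (meso endoperoxide)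
Conditions: O2, tetraphenylporphyrin (cat.), visible light, CH2Cl2, 0 °C
Reagents that add atoms: dioxygen, O=O
Why: The [4+2] cycloaddition of photosensitised singlet oxygen to the s-cis-locked diene places both C–O bonds on one face and gives a meso compound ready for desymmetrisation.

Step 12
Reactants: 19 meso endoperoxide
Product: 20 (4R)-4-hydroxycyclohex-2-en-1-one
Conditions: 9-O-acetylcupreidine (10 mol %), CH2Cl2, rt
Reagents that add atoms: none
Why: In the desymmetrising Kornblum–DeLaMare rearrangement the chiral amine base removes one of the two enantiotopic bridgehead hydrogens with O–O cleavage, so the deprotonated carbon becomes the ketone and the untouched (R)-bridgehead remains as C4'.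

Step 13
Reactants: 20 (4R)-4-hydroxycyclohex-2-en-1-one
Product: 21 (4R)-4-(trimethylsilyloxy)cyclohex-2-en-1-one
Conditions: Me3SiCl, Et3N, CH2Cl2, 0 °C
Reagents that add atoms: chlorotrimethylsilane, C[Si](C)(C)Cl
Why: Silylation gives an ether that tolerates an aryllithium at −78 °C and can later be removed by mild base alone, without acid or fluoride.

Step 14
Reactants: 22 5-bromo-2,4-dichloropyridine
Product: 23 5-bromo-2,4-bis[2-(trimethylsilyl)ethoxy]pyridine
Conditions: Me3SiCH2CH2OH, NaH, NMP, 0 → 90 °C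
Reagents that add atoms: 2-(trimethylsilyl)ethanol, C[Si](C)(C)CCO
Why: In this twofold nucleophilic aromatic substitution both chlorides sit ortho or para to the ring nitrogen and are displaced by the alkoxide, whereas the C5 bromide, meta to nitrogen, is not activated and survives as the handle for metalation.

Step 15
Reactants: 23 5-bromo-2,4-bis[2-(trimethylsilyl)ethoxy]pyridine; 21 (4R)-4-(trimethylsilyloxy)cyclohex-2-en-1-one
Product: 26 (1R,4R)-4-{4,6-bis[2-(trimethylsilyl)ethoxy]pyridin-3-yl}-4-(triethylsilyloxy)cyclohex-2-en-1-ol, via pyridyllithium 24 (not isolated), via bis-silyl ether 25 (not isolated)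
Conditions: n-BuLi, THF, −78 °C; 21, −78 °C; Et3SiOTf, −78 → 0 °C; then K2CO3, MeOH, 0 °C
Reagents that add atoms: triethylsilyl trifluoromethanesulfonate, CC[Si](CC)(CC)OS(=O)(=O)C(F)(F)F
Why: Bromine–lithium exchange is followed by 1,2-addition to the enone carbonyl, in which the ortho-alkoxy-substituted aryl group is expected to enter along the equatorial trajectory of the half-chair holding the C4' silyloxy group pseudoaxial, which places pyridyl and C4'–O cis (C1'–O and C4'–O trans), after which the tertiary alkoxide is capped in situ as its TES ether and basic methanolysis frees only the secondary TMS ether.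

Step 16
Reactants: 26 allylic alcohol
Product: 28 (1R,4R)-4-{5-iodo-4,6-bis[2-(trimethylsilyl)ethoxy]pyridin-3-yl}-4-(triethylsilyloxy)cyclohex-2-en-1-ol, via dilithio species 27 (not isolated)
Conditions: lithium 2,2,6,6-tetramethylpiperidide (2.5 equiv), THF, −78 → −40 °C; ICH2CH2I, −78 °C
Reagents that add atoms: 1,2-diiodoethane, ICCI
Why: In this directed ortho-metalation the hindered amide base removes, after the hydroxyl proton, the pyridine C3–H, the most acidic ring hydrogen because it lies between two coordinating alkoxy groups, and the aryllithium is iodinated by 1,2-diiodoethane, which spares the lithium alkoxide.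

Step 17
Reactants: 28 iodo allylic alcohol
Product: 30 3-iodo-5-[(1R,2S,5R,6R)-5-hydroxy-2-(triethylsilyloxy)-7-oxabicyclo[4.1.0]heptan-2-yl]-2,4-bis[2-(trimethylsilyl)ethoxy]pyridine 1-oxide, via epoxy alcohol 29 (not isolated)
Conditions: m-CPBA (3 equiv), NaHCO3, CH2Cl2, 0 °C → rt
Reagents that add atoms: 3-chloroperoxybenzoic acid, O=C(OO)c1cccc(Cl)c1
Why: In this hydroxyl-directed peracid epoxidation combined with pyridine N-oxidation, hydrogen bonding to the free C4' hydroxyl delivers the first equivalent of peracid to the alkene face cis to it, which is also the face away from the pseudoaxial C1' silyl ether, so C5' and C6' are set with the oxirane cis to C4'–OH and trans to C1'–O, and further peracid oxidises the only basic nitrogen while no other alkene is yet in the molecule.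

Step 18
Reactants: 30 epoxy alcohol N-oxide
Product: 31 3-iodo-5-[(1R,2S,5R,6S)-2,5-bis(triethylsilyloxy)-7-oxabicyclo[4.1.0]heptan-2-yl]-2,4-bis[2-(trimethylsilyl)ethoxy]pyridine 1-oxide
Conditions: Et3SiCl, imidazole, CH2Cl2, 0 °C → rt
Reagents that add atoms: chlorotriethylsilane, CC[Si](CC)(CC)Cl
Why: Standard silylation of the only free hydroxyl group masks it against the Grignard reagent of step 19 and the oxidant of step 20 (the changed descriptor reflects ligand priorities only).

Step 19
Reactants: 31 iodopyridine N-oxide; 17 decalin aldehyde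
Product: 33 3-{hydroxy[(1R,2S,4aR,8aR)-2-methyl-1,2,4a,5,6,7,8,8a-octahydronaphthalen-1-yl]methyl} analogue of 31 (iodine replaced; both carbinol epimers), via pyridylmagnesium chloride 32 (not isolated)
Conditions: i-PrMgCl·LiCl, THF, −40 °C; then 17, −40 → 0 °C
Reagents that add atoms: none
Why: Iodine–magnesium exchange, which is known to outrun deprotonation and ring addition on iodopyridine N-oxides and is helped here by the two flanking alkoxy groups, gives an arylmagnesium reagent that adds to the aldehyde carbonyl, and the new carbinol centre needs no control because it is oxidised in step 20.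

Step 20
Reactants: 33 carbinol
Product: 34 3-[(1R,2S,4aR,8aR)-2-methyl-1,2,4a,5,6,7,8,8a-octahydronaphthalene-1-carbonyl]-5-[(1R,2S,5R,6S)-2,5-bis(triethylsilyloxy)-7-oxabicyclo[4.1.0]heptan-2-yl]-2,4-bis[2-(trimethylsilyl)ethoxy]pyridine 1-oxide
Conditions: Dess–Martin periodinane, NaHCO3, CH2Cl2, 0 °C → rt
Reagents that add atoms: none
Why: Dess–Martin oxidation converts both carbinol epimers into one aryl ketone and leaves the alkene, oxirane, silyl ethers and N-oxide alone.

Step 21
Reactants: 34 protected ketone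
Product: 35 fischerin
Conditions: TASF (excess), DMF, 0 °C → rt; pH 6 phosphate buffer
Reagents that add atoms: none
Why: Fluoride attacks all four silicon centres, so the two TES ethers give the free C1' and C4' alcohols and the two TMSE ethers fragment to ethene with expulsion of pyridinolate leaving groups as good as carboxylates, after which the 2-hydroxypyridine N-oxide settles as its 1-hydroxy-2-pyridone tautomer without any acid, strong base or reductant that could harm the oxirane, the alkene or the N–O bond.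

**Compound list**

1 | 1,3-oxazolidin-2-one | O=C1NCCO1 | starting material
2 | (E)-but-2-enoyl chloride | C/C=C/C(=O)Cl | starting material
3 | lithium 2-oxo-1,3-oxazolidin-3-ide | [Li]N1CCOC1=O | intermediate
4 | 3-[(E)-but-2-enoyl]-1,3-oxazolidin-2-one | C/C=C/C(=O)N1CCOC1=O | intermediate
5 | trans-1-methoxy-3-(trimethylsilyloxy)buta-1,3-diene | CO/C=C/C(=C)O[Si](C)(C)C | starting material
6 | 3-{[(1R,2S,6S)-2-methoxy-6-methyl-4-(trimethylsilyloxy)cyclohex-3-en-1-yl]carbonyl}-1,3-oxazolidin-2-one | C[C@H]1CC(O[Si](C)(C)C)=C[C@H](OC)[C@@H]1C(=O)N2CCOC2=O | intermediate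
7 | [(1S,2R,6S)-2-methoxy-6-methyl-4-(trimethylsilyloxy)cyclohex-3-en-1-yl]methanol | C[C@H]1CC(O[Si](C)(C)C)=C[C@H](OC)[C@@H]1CO | intermediate
8 | (4R,5S)-4-(hydroxymethyl)-5-methylcyclohex-2-en-1-one | C[C@H]1CC(=O)C=C[C@@H]1CO | intermediate
9 | (4R,5S)-4-{[tert-butyl(diphenyl)silyl]oxymethyl}-5-methylcyclohex-2-en-1-one | C[C@H]1CC(=O)C=C[C@@H]1CO[Si](c2ccccc2)(c3ccccc3)C(C)(C)C | intermediate
10 | buta-1,3-diene | C=CC=C | starting material
11 | (3S,4R,4aS,8aS)-4-{[tert-butyl(diphenyl)silyl]oxymethyl}-3-methyl-3,4,4a,5,8,8a-hexahydronaphthalen-1(2H)-one | C[C@H]1CC(=O)[C@H]2CC=CC[C@H]2[C@@H]1CO[Si](c3ccccc3)(c4ccccc4)C(C)(C)C | intermediate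
12 | (3S,4R,4aS,8aS)-4-{[tert-butyl(diphenyl)silyl]oxymethyl}-3-methyloctahydronaphthalen-1(2H)-one | C[C@H]1CC(=O)[C@H]2CCCC[C@H]2[C@@H]1CO[Si](c3ccccc3)(c4ccccc4)C(C)(C)C | intermediate
13 | potassium C3=C4 enolate of 12 | C[C@H]1C=C([O-])[C@H]2CCCC[C@H]2[C@@H]1CO[Si](c3ccccc3)(c4ccccc4)C(C)(C)C.[K+] | intermediate
14 | (3R,4R,4aS,8aS)-4-{[tert-butyl(diphenyl)silyl]oxymethyl}-3-methyl-3,4,4a,5,6,7,8,8a-octahydronaphthalen-1-yl trifluoromethanesulfonate | C[C@H]1C=C(OS(=O)(=O)C(F)(F)F)[C@H]2CCCC[C@H]2[C@@H]1CO[Si](c3ccccc3)(c4ccccc4)C(C)(C)C | intermediate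
15 | tert-butyl{[(1R,2S,4aR,8aR)-2-methyl-1,2,4a,5,6,7,8,8a-octahydronaphthalen-1-yl]methoxy}diphenylsilane | C[C@H]1C=C[C@H]2CCCC[C@H]2[C@@H]1CO[Si](c3ccccc3)(c4ccccc4)C(C)(C)C | intermediate
16 | [(1R,2S,4aR,8aR)-2-methyl-1,2,4a,5,6,7,8,8a-octahydronaphthalen-1-yl]methanol | C[C@H]1C=C[C@H]2CCCC[C@H]2[C@@H]1CO | intermediate
17 | (1R,2S,4aR,8aR)-2-methyl-1,2,4a,5,6,7,8,8a-octahydronaphthalene-1-carbaldehyde | C[C@H]1C=C[C@H]2CCCC[C@H]2[C@@H]1C=O | intermediate
18 | cyclohexa-1,3-diene | C1=CC=CCC1 | starting material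
19 | (1R,4S)-2,3-dioxabicyclo[2.2.2]oct-5-ene | C1=C[C@H]2CC[C@@H]1OO2 | intermediate
20 | (4R)-4-hydroxycyclohex-2-en-1-one | O=C1C=C[C@H](O)CC1 | intermediate
21 | (4R)-4-(trimethylsilyloxy)cyclohex-2-en-1-one | O=C1C=C[C@H](O[Si](C)(C)C)CC1 | intermediate
22 | 5-bromo-2,4-dichloropyridine | Clc1cc(Cl)c(Br)cn1 | starting material
23 | 5-bromo-2,4-bis[2-(trimethylsilyl)ethoxy]pyridine | C[Si](C)(C)CCOc1cc(OCC[Si](C)(C)C)c(Br)cn1 | intermediate
24 | {4,6-bis[2-(trimethylsilyl)ethoxy]pyridin-3-yl}lithium | C[Si](C)(C)CCOc1cc(OCC[Si](C)(C)C)c([Li])cn1 | intermediate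
25 | 5-[(1R,4R)-1-(triethylsilyloxy)-4-(trimethylsilyloxy)cyclohex-2-en-1-yl]-2,4-bis[2-(trimethylsilyl)ethoxy]pyridine | C[Si](C)(C)CCOc1cc(OCC[Si](C)(C)C)c(cn1)[C@@]2(O[Si](CC)(CC)CC)CC[C@@H](O[Si](C)(C)C)C=C2 | intermediate
26 | (1R,4R)-4-{4,6-bis[2-(trimethylsilyl)ethoxy]pyridin-3-yl}-4-(triethylsilyloxy)cyclohex-2-en-1-ol | C[Si](C)(C)CCOc1cc(OCC[Si](C)(C)C)c(cn1)[C@@]2(O[Si](CC)(CC)CC)CC[C@@H](O)C=C2 | intermediate
27 | C3-lithio lithium alkoxide of 26 | C[Si](C)(C)CCOc1c([Li])c(OCC[Si](C)(C)C)c(cn1)[C@@]2(O[Si](CC)(CC)CC)CC[C@@H](O[Li])C=C2 | intermediate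
28 | (1R,4R)-4-{5-iodo-4,6-bis[2-(trimethylsilyl)ethoxy]pyridin-3-yl}-4-(triethylsilyloxy)cyclohex-2-en-1-ol | C[Si](C)(C)CCOc1c(I)c(OCC[Si](C)(C)C)c(cn1)[C@@]2(O[Si](CC)(CC)CC)CC[C@@H](O)C=C2 | intermediate
29 | 3-iodo-5-[(1R,2S,5R,6R)-5-hydroxy-2-(triethylsilyloxy)-7-oxabicyclo[4.1.0]heptan-2-yl]-2,4-bis[2-(trimethylsilyl)ethoxy]pyridine | C[Si](C)(C)CCOc1c(I)c(OCC[Si](C)(C)C)c(cn1)[C@@]2(O[Si](CC)(CC)CC)CC[C@@H](O)[C@H]3O[C@H]32 | intermediate
30 | 1-oxide of 29 | C[Si](C)(C)CCOc1c(I)c(OCC[Si](C)(C)C)c(c[n+]1[O-])[C@@]2(O[Si](CC)(CC)CC)CC[C@@H](O)[C@H]3O[C@H]32 | intermediate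
31 | 3-iodo-5-[(1R,2S,5R,6S)-2,5-bis(triethylsilyloxy)-7-oxabicyclo[4.1.0]heptan-2-yl]-2,4-bis[2-(trimethylsilyl)ethoxy]pyridine 1-oxide | C[Si](C)(C)CCOc1c(I)c(OCC[Si](C)(C)C)c(c[n+]1[O-])[C@@]2(O[Si](CC)(CC)CC)CC[C@@H](O[Si](CC)(CC)CC)[C@H]3O[C@H]32 | intermediate
32 | pyridin-3-ylmagnesium chloride derived from 31 | C[Si](C)(C)CCOc1c([Mg]Cl)c(OCC[Si](C)(C)C)c(c[n+]1[O-])[C@@]2(O[Si](CC)(CC)CC)CC[C@@H](O[Si](CC)(CC)CC)[C@H]3O[C@H]32 | intermediate
33 | decalinyl(pyridyl)carbinol, both epimers at the carbinol carbon | C[C@H]1C=C[C@H]2CCCC[C@H]2[C@@H]1C(O)c3c(OCC[Si](C)(C)C)c(c[n+]([O-])c3OCC[Si](C)(C)C)[C@@]4(O[Si](CC)(CC)CC)CC[C@@H](O[Si](CC)(CC)CC)[C@H]5O[C@H]54 | intermediate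
34 | fully protected ketone (bis-TMSE, bis-TES, N-oxide) | C[C@H]1C=C[C@H]2CCCC[C@H]2[C@@H]1C(=O)c3c(OCC[Si](C)(C)C)c(c[n+]([O-])c3OCC[Si](C)(C)C)[C@@]4(O[Si](CC)(CC)CC)CC[C@@H](O[Si](CC)(CC)CC)[C@H]5O[C@H]54 | intermediate
35 | fischerin, 5-[(1R,2S,5R,6R)-2,5-dihydroxy-7-oxabicyclo[4.1.0]heptan-2-yl]-1,4-dihydroxy-3-[(1R,2S,4aR,8aR)-2-methyl-1,2,4a,5,6,7,8,8a-octahydronaphthalene-1-carbonyl]pyridin-2(1H)-one | C[C@H]1C=C[C@H]2CCCC[C@H]2[C@@H]1C(=O)c1c(O)c([C@@]2(O)CC[C@@H](O)[C@H]3O[C@H]32)cn(O)c1=O | target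

**Step count**

Total steps: 21. Longest linear sequence: 13 (steps 1–10, then 19–21).

**Steps most likely to fail**

**Step 5.**
- What may go wrong: facial selectivity may erode. The trans-diequatorial C1/C2 substituents lock the half-chair, so approach anti to the side chain must pass through a boat-like ring A while the other face offers a chair-like path. Slow turnover would also lengthen exposure to the Lewis acid and allow epimerisation at C4a.
- Fallback: the same butadiene cycloaddition is run before the methyl group is present, and the methyl group is brought in by a stereospecific allylic substitution. It sets out from 5. Cycloaddition with commercial 3-acryloyl-1,3-oxazolidin-2-one F1 under the catalyst of step 2 gives the des-methyl adduct F2. LiAlH4 reduction and acidic unmasking give (4R)-4-(hydroxymethyl)cyclohex-2-en-1-one F3. Silylation gives its TBDPS ether F4, whose half-chair is free to place the side chain pseudoaxially, so that anti attack is chair-like. Butadiene and EtAlCl2 give the des-methyl cis-octalone F5, and hydrogenation gives the des-methyl cis-decalone F6. Kinetic enolisation with LiN(i-Pr)2 and dehydrogenation with N-tert-butylbenzenesulfinimidoyl chloride at −78 °C give the C2=C3 enone F7. NaBH4/CeCl3 reduction from the face opposite the axial C5 methylene gives the allylic alcohol F8 (C4–OH cis to C5), and phenyl isocyanate gives the N-phenylcarbamate F9. Deprotonation and treatment with MeLi/CuI then deliver methyl to C2 in a carbamate-directed syn-SN2' displacement on the face of the leaving group. This sets C2 and the C3=C4 alkene together and comes back to the route at 15.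

**Step 15.**
- What may go wrong: facial selectivity in the carbonyl addition may be poor or inverted, because the C4' substituent is remote and the half-chair is mobile. Competing enolisation of 21 is also possible.
- Fallback: if the aryl group prefers to enter anti to the silyloxy group, that preference is used. It sets out from 19, which the pseudoenantiomeric catalyst 9-O-acetylcupreine converts into (4S)-4-hydroxycyclohex-2-en-1-one F10. Silylation gives its TMS ether F11. Addition of 24 followed by Et3SiOTf gives the C4'-epimeric bis-silyl ether F12, with C1' as required. K2CO3/MeOH gives the C4'-epimeric allylic alcohol F13. Mitsunobu inversion at C4' with 4-nitrobenzoic acid, PPh3 and diisopropyl azodicarboxylate gives the 4-nitrobenzoate F14. Methanolysis (K2CO3, MeOH) comes back to the route at 26.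

**Step 19.**
- What may go wrong: iodine–magnesium exchange on the electron-rich, crowded ring may be incomplete, the isopropyl Grignard reagent may attack C6 of the N-oxide, or addition to the α-branched aldehyde may be sluggish.
- Fallback: the N–O bond is introduced last, so that the organometallic step runs on a plain pyridine, where halogen–lithium exchange and aldehyde addition are routine. It sets out from 28. VO(acac)2/t-BuOOH epoxidises only the allylic alcohol and stops at 29. Et3SiCl/imidazole gives the bis-TES iodopyridine F15. n-BuLi at −78 °C followed by 17 gives the pyridyl carbinol F16. Dess–Martin oxidation gives the pyridyl ketone F17, and TASF gives N-deoxyfischerin F18. Persilylation (HN(SiMe3)2, Me3SiCl) is followed by oxidation of the silylated pyridone with MoO(O2)2·pyridine·HMPA, a peroxo complex known to hydroxylate silylated lactam nitrogen in the presence of alkenes. Aqueous EDTA work-up then comes back to the route at 35.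

**Further compounds**

F1 | step 5 | 3-acryloyl-1,3-oxazolidin-2-one | C=CC(=O)N1CCOC1=O
F2 | step 5 | 3-{[(1R,2S)-2-methoxy-4-(trimethylsilyloxy)cyclohex-3-en-1-yl]carbonyl}-1,3-oxazolidin-2-one | C1CC(O[Si](C)(C)C)=C[C@H](OC)[C@@H]1C(=O)N2CCOC2=O
F3 | step 5 | (4R)-4-(hydroxymethyl)cyclohex-2-en-1-one | C1CC(=O)C=C[C@@H]1CO
F4 | step 5 | (4R)-4-{[tert-butyl(diphenyl)silyl]oxymethyl}cyclohex-2-en-1-one | C1CC(=O)C=C[C@@H]1CO[Si](c2ccccc2)(c3ccccc3)C(C)(C)C
F5 | step 5 | (4R,4aS,8aS)-4-{[tert-butyl(diphenyl)silyl]oxymethyl}-3,4,4a,5,8,8a-hexahydronaphthalen-1(2H)-one | C1CC(=O)[C@H]2CC=CC[C@H]2[C@@H]1CO[Si](c3ccccc3)(c4ccccc4)C(C)(C)C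
F6 | step 5 | (4R,4aS,8aS)-4-{[tert-butyl(diphenyl)silyl]oxymethyl}octahydronaphthalen-1(2H)-one | C1CC(=O)[C@H]2CCCC[C@H]2[C@@H]1CO[Si](c3ccccc3)(c4ccccc4)C(C)(C)C
F7 | step 5 | (4R,4aS,8aS)-4-{[tert-butyl(diphenyl)silyl]oxymethyl}-4a,5,6,7,8,8a-hexahydronaphthalen-1(4H)-one | C1=CC(=O)[C@H]2CCCC[C@H]2[C@@H]1CO[Si](c3ccccc3)(c4ccccc4)C(C)(C)C
F8 | step 5 | allylic alcohol from F7, C4–OH cis to C5 | C1=C[C@@H](O)[C@H]2CCCC[C@H]2[C@@H]1CO[Si](c3ccccc3)(c4ccccc4)C(C)(C)C
F9 | step 5 | N-phenylcarbamate of F8 | C1=C[C@@H](OC(=O)Nc5ccccc5)[C@H]2CCCC[C@H]2[C@@H]1CO[Si](c3ccccc3)(c4ccccc4)C(C)(C)C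
F10 | step 15 | (4S)-4-hydroxycyclohex-2-en-1-one | O=C1C=C[C@@H](O)CC1
F11 | step 15 | (4S)-4-(trimethylsilyloxy)cyclohex-2-en-1-one | O=C1C=C[C@@H](O[Si](C)(C)C)CC1
F12 | step 15 | 5-[(1R,4S)-1-(triethylsilyloxy)-4-(trimethylsilyloxy)cyclohex-2-en-1-yl]-2,4-bis[2-(trimethylsilyl)ethoxy]pyridine | C[Si](C)(C)CCOc1cc(OCC[Si](C)(C)C)c(cn1)[C@@]2(O[Si](CC)(CC)CC)CC[C@H](O[Si](C)(C)C)C=C2
F13 | step 15 | (1S,4R)-4-{4,6-bis[2-(trimethylsilyl)ethoxy]pyridin-3-yl}-4-(triethylsilyloxy)cyclohex-2-en-1-ol | C[Si](C)(C)CCOc1cc(OCC[Si](C)(C)C)c(cn1)[C@@]2(O[Si](CC)(CC)CC)CC[C@H](O)C=C2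
F14 | step 15 | (1R,4R)-4-{4,6-bis[2-(trimethylsilyl)ethoxy]pyridin-3-yl}-4-(triethylsilyloxy)cyclohex-2-en-1-yl 4-nitrobenzoate | C[Si](C)(C)CCOc1cc(OCC[Si](C)(C)C)c(cn1)[C@@]2(O[Si](CC)(CC)CC)CC[C@@H](OC(=O)c3ccc(cc3)[N+](=O)[O-])C=C2
F15 | step 19 | 3-iodo-5-[(1R,2S,5R,6S)-2,5-bis(triethylsilyloxy)-7-oxabicyclo[4.1.0]heptan-2-yl]-2,4-bis[2-(trimethylsilyl)ethoxy]pyridine | C[Si](C)(C)CCOc1c(I)c(OCC[Si](C)(C)C)c(cn1)[C@@]2(O[Si](CC)(CC)CC)CC[C@@H](O[Si](CC)(CC)CC)[C@H]3O[C@H]32
F16 | step 19 | decalinyl(pyridyl)carbinol without N-oxide, both carbinol epimers | C[C@H]1C=C[C@H]2CCCC[C@H]2[C@@H]1C(O)c3c(OCC[Si](C)(C)C)c(cnc3OCC[Si](C)(C)C)[C@@]4(O[Si](CC)(CC)CC)CC[C@@H](O[Si](CC)(CC)CC)[C@H]5O[C@H]54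
F17 | step 19 | protected ketone without N-oxide | C[C@H]1C=C[C@H]2CCCC[C@H]2[C@@H]1C(=O)c3c(OCC[Si](C)(C)C)c(cnc3OCC[Si](C)(C)C)[C@@]4(O[Si](CC)(CC)CC)CC[C@@H](O[Si](CC)(CC)CC)[C@H]5O[C@H]54
F18 | step 19 | N-deoxyfischerin | C[C@H]1C=C[C@H]2CCCC[C@H]2[C@@H]1C(=O)c1c(O)c([C@@]2(O)CC[C@@H](O)[C@H]3O[C@H]32)c[nH]c1=O
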